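The numbers in the tables are simulated with constants of no real substance; the scatter is artificial.

Which species leads after 1.0 h is the open question for green, blue and ochre, and green is charged close to gamma.

| setting | gamma | theta | delta | green | blue | ochre |
|---|---|---|---|---|---|---|
| starting material | 10 mM | 10 mM | 10 mM | 10 mM | 10 mM | 10 mM |
| reagent in the second phase | 15 mM | 61 mM | 140 mM | 20.0 mM | 60.0 mM | 180 mM |
| protic impurity | 5 mM | 5 mM | 5 mM | 5.00 mM | 5.00 mM | 5.00 mM |
| remark | run made earlier | run made earlier | run made earlier |  |  |  |
| time |  |  |  | 1.0 h | 1.0 h | 1.0 h |
| volume of the second phase over the first |  |  |  | 1.0 | 1.0 | 1.0 |

- gamma (time / min: side product / %, starting material / %, target / %): 15.0: 14.6, 61.3, 22.0; 30.0: 34.8, 37.1, 31.0; 50.0: 49.0, 12.3, 38.3; 60.0: 55.5, 5.3, 39.6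
- theta (time / min: side product / %, starting material / %, target / %): 8.00: 11.9, 28.8, 60.0; 20.0: 20.1, 0, 82.3; 40.0: 18.9, 0, 80.7; 60.0: 17.8, 1.1, 81.8
- delta (time / min: side product / %, starting material / %, target / %): 5.00: 8.8, 16.2, 77.2; 12.0: 8.3, 0, 90.6; 25.0: 9.8, 0.6, 88.7; 60.0: 12.7, 2.3, 89.4

(each reading ± 1 percentage point)

- a species is counted by the starting material in it: one side product counts as two
- in the second phase: reagent in the second phase; everything else is in the first
- charges count per volume of the first phase; a concentration in a rate is the amount of a species over the volume of its own phase; every rate counts per litre of the first phase
- the earlier runs hold the two phases in the same ratio of volumes as the flask asked about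

- which of these there is most of at the end, counted by the starting material in it, green (target / side product / starting material)
- which of these there is most of at the end, counted by the starting material in it, blue (target / side product / starting material)
- which of these there is most of at the end, counted by the starting material in it, ochre (target / side product / starting material)
- amount of the one of these that there is most of at the end, in percent of the starting material charged, green
- amount of the one of these that there is most of at the end, in percent of the starting material charged, blue
- amount of the one of these that there is most of at the end, in percent of the starting material charged, ochre

Green holds 5.00 mM more reagent in the second phase than gamma, and gamma at 60.0 min reads more side product than target, 55.5% against 39.6%. If each protic impurity takes one reagent, the net reagent n = c(reagent in the second phase) − c(protic impurity) is 10.0 mM in gamma and 15.0 mM in green.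

Theta and delta show what n does once their starting material reads zero, at 20.0 min and 12.0 min. Side product over target, times n, reads 13.7 mM in theta and 12.4 mM in delta, though n differs widely. Their mean, 13.0 mM, is the loss constant, a kind of selectivity factor: side product over target at the end, times net reagent, with starting material held at 10 mM. Target's share of what has reacted is then n over n plus the loss constant.

The loss constant is larger than gamma's n, so side product leads there. The rule gives gamma 43.5%, and gamma's own readings at 60.0 min, which did not enter the constant, give 41.6%. It is smaller than green's n, so target should lead in green. Taking the starting material as reacted by 1.0 h, my reckoning gives target 53.5% in green, 80.9% in blue and 93.1% in ochre.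

The forecast names target, target and target as the largest, at 51%, 81% and 92%, and says of green: “Target leads, but narrowly”. On green its 51% stands against the 53.5% reckoned here.

    reagent in the reaction phase ⇌ reagent in the second phase, rate k1*([reagent in the reaction phase] - [reagent in the second phase]/K1) per volume of the first phase (partition coefficient = 2.50, kL = 0.0685 min⁻¹)
    starting material + reagent in the reaction phase → target (k = 166 M⁻¹ min⁻¹)
    reagent in the reaction phase + protic impurity → quenched reagent (k = 211 M⁻¹ min⁻¹)
    reagent in the reaction phase → decomposed reagent (k = 0.0281 min⁻¹)
    starting material + target → side product (k = 5.28 M⁻¹ min⁻¹)

Green ends with 54.2% of target, blue with 80.9% and ochre with 91.9%, and green's end gives back a loss constant of 12.6 mM. Green's narrow lead comes from the passing of starting material + target into side product, acting together with the drag of the crossing of reagent in the second phase over to reagent in the reaction phase: target reaches 95.0% without the first and 88.9% at perfect contact. For a neighbour of blue with 12 mM of protic impurity, the loss constant gives 78.7% of target, and that flask holds 74.6%.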